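Remarks on the chemistry (assumptions, one line each):
- Neolignan locants are used throughout; on the dihydrobenzofuran C7 = C2, C8 = C3, C1' = C5 and C5' = C7. The descriptors 3S for 8–13 and 2R,3S for 15–18 were re-derived from the SMILES strings and agree with 7R,8S of the target.
- The sense of induction of the (R)-BINAP–rhodium catalyst on 7 is assumed to follow that of simple (E)-crotonates (aryl delivered to the face that gives the 3S ester); if 8 turned out to be the antipode, (S)-BINAP would be used and nothing else would change.
- Compounds 7 and 9 are taken as catalogue compounds. A one-flask sequence with a non-isolated intermediate is counted as one step.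

## Structural features

The target is a 2-aryl-3-hydroxymethyl-2,3-dihydrobenzofuran. Ring A (3,4,5-trimethoxyphenyl) sits on C7; ring B is the fused arene with a methoxy group at C5' and an (E)-3-hydroxyprop-1-enyl chain at C1'; ring C is the five-membered ether ring O4'–C7–C8–C3'–C4'. C7 and C8 are the only stereocentres; they are adjacent, and ring A and the C9 hydroxymethyl group are trans (7R,8S). C7 is benzylic to ring A and carries the aryl ether oxygen, so the C7–O4' bond can ionise under acid; because the trans ring is the more stable one, reversible ionisation works for the target and not against it. The cinnamyl alcohol is the most fragile group (acid, oxidants, hydrogenation), both arenes are electron-rich and oxidisable, and a free C9 hydroxyl beside a C7 carboxyl group would lactonise. The real difficulty is C8, a benzylic methine that has to be made in one absolute configuration and must then dictate C7. The key step uses the position of C7 between ring A and O4': a carboxyl group on C7 can leave as CO2 on anodic oxidation, ring A stabilises the cation that remains, and the phenol oxygen O4' of ring B, held in a 1,5-relationship through C8 and C3', captures it and closes ring C.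

## Logic of the disconnections

18 to 17: no skeletal bond is cut; the C9' alcohol is traced back to a methyl ester. The acid-sensitive allylic alcohol is thereby made in the last step. The forward step must reduce the ester 1,2-selectively, leave C7'=C8' alone and tolerate the free C9 hydroxyl.

17 to 15 (through 16): the C7'=C8' double bond is cut, leaving an aryl aldehyde and a two-carbon stabilised ylide. The aldehyde is carried as a dioxolane and O9 as a silyl ether, and one acid treatment removes both. The forward step must give the E alkene, and the acid must not damage ring C; if C7–O4' ionises it can only re-close to the trans ring.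

15 to 13 (through 14): the O4'–C7 bond is cut and a carboxyl group is put back on C7. Ring C opens to an acyclic acid whose only defined centre is C8, so C7 need not be controlled in any earlier step. The forward step must take electrons from the carboxylate and not from the phenol or the arenes, and must close trans. Since 13 is a 3-(2-hydroxyaryl)propanoic acid that acid would lactonise, it is released under neutral conditions and used at once.

13 to 12 to 11: only protecting groups change (phenol benzyl ether, ethyl ester). The phenol has to stay masked through the organometallic steps, and the benzyl group is chosen because it leaves without acid or base. The forward steps must spare the dioxolane and the silyl ether.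

11 to 8 and 9: the C7–C1 bond to ring A is cut. Ring A then arrives as a simple aryl bromide and C7 becomes the α-carbon of an ester. The forward step must arylate a β-branched enolate once without ester self-condensation; C8 is not acidic and stays intact.

8 to 6 and 7: the C8–C3' bond is cut. This is the one catalyst-controlled stereocentre: ring B is delivered as an aryl–rhodium species to one face of an (E)-enoate that already holds C7, C9 and the carboxyl carbon. The forward step needs high facial selectivity with an ortho-alkoxy arylboronic acid and must outrun protodeboronation.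

6 to 3 to 2 to 1: the C–B bond comes from C–Br, the dioxolane from the aldehyde, the benzyl ether from the phenol. Compound 1 already carries every ring B substituent in the right place, so no aromatic substitution chemistry is needed.

## Other disconnections considered

Alternative 1: The cut is C7–C1 (ring A) together with C8–C3' (ring B). In the forward step the (E)-alkenyl boronate A2 and the aryllithium A3 (from 9) give a boron ate complex. The arylpalladium species from the ring B bromide A4, Pd(OAc)2 and MandyPhos then induces a 1,2-shift of ring A from boron to C7, anti to palladium, and reductive elimination puts ring B on C8 to give A1.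
- In favour: both aryl–carbon bonds and both stereocentres form in one catalytic enantioselective step, the cinnamate is already in place, and A4 is about two steps from 1. The whole route could be around six or seven steps, so on convergence and step economy this plan is better than the chosen one.
- Against: β-substituted alkenyl pinacol boronates tend to transfer the alkenyl group (Suzuki–Miyaura path) instead of undergoing the shift. Bromide ion retards the cationic palladium pathway. Palladium on C8 has the C9 silyloxy group in a β-position, so β-oxygen elimination can compete.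
- Comparison: A1 still lacks ring C. Oxidation of C7–B proceeds with retention and gives the alcohol on the face that matches the trans ring, so an invertive closure would give the cis ring. Closure therefore has to go through the C7 cation, exactly as in the chosen plan, and the catalyst control over C7 is not used. Both plans thus set C8 by catalyst and C7 by cation capture; the chosen plan reaches the cation in one step from the carboxylate.

Alternative 2: The cut is C7–C8. In the forward step the aryldiazoacetate A6 is decomposed by Rh2(S-PTTL)4, the tetracarboxylate of divalent rhodium. The carbene at C8 inserts into the benzylic C7–H bond of the trimethoxybenzyl ether and gives the cis ester A5; base then epimerises C8 to the trans ester A7.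
- In favour: this reaction type is established for exactly this ring system. On precedent it is the better plan, since the chosen key step has none in its intramolecular form. C7 is set directly by the catalyst, and C8 is corrected thermodynamically next to the ester.
- Against: a diazo compound has to be made and handled. A6 needs a one-carbon homologation on ring B, O-alkylation and diazo transfer before the key step. The electron-rich trimethoxyarene can divert the carbene (cyclopropanation, oxonium ylide). After A7 the ester must be reduced and the C1' bromide turned into the propenol by a Mizoroki–Heck reaction and a second reduction.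
- Comparison: the roles are mirrored (here C7 by catalyst and C8 by equilibration, in the chosen plan C8 by catalyst and C7 by substrate). The step count is expected to be about equal or slightly higher, around eleven or twelve.

Alternative 3: The cuts are C7–C8 and O4'–C7. In the forward step Cs2CO3 releases the ortho-quinone methide from sulfone A9 and the ylide from the chiral sulfonium salt A10. The ylide carbon (C7) adds to C8 and the phenoxide displaces the sulfide at C7, giving A8.
- In favour: two bonds and ring C form in one convergent step. The trans ring follows from the anti betaine and the invertive displacement. The [4+1] annulation of ortho-quinone methides with sulfur ylides is a known reaction type. The ring is closed through the same O4'–C7 bond as in the chosen plan, so the two are equal on the ring-closing logic, and this plan is better on convergence.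
- Against: the quinone methide here carries an alkyl substituent with hydrogens on C9 and can tautomerise to a vinyl phenol. The ylide is only semi-stabilised, so enantiocontrol by a stoichiometric chiral sulfide is less secure. 3,4,5-Trimethoxybenzyl sulfonium salts ionise easily. A9 takes several steps, and A8 still needs two or three steps to convert the bromide into the propenol.
- Comparison: the step count is about the same as the chosen plan. Absolute control would rest on a stoichiometric reagent, whereas the chosen plan uses a catalytic conjugate addition of a well-understood type.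

Key step: step 8

## Route

Step 1
Reactants: 1 3-bromo-4-hydroxy-5-methoxybenzaldehyde (5-bromovanillin)
Product: 2 4-(benzyloxy)-3-bromo-5-methoxybenzaldehyde
Conditions: BnBr (1.1 equiv), K2CO3 (1.5 equiv), DMF, 60 °C
Reagents that add atoms: benzyl bromide, BrCc1ccccc1
Why: Williamson ether synthesis; the phenoxide is made acidic by the para formyl group and is alkylated cleanly on oxygen despite the two ortho substituents.

Step 2
Reactants: 2 4-(benzyloxy)-3-bromo-5-methoxybenzaldehyde
Product: 3 2-[4-(benzyloxy)-3-bromo-5-methoxyphenyl]-1,3-dioxolane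
Conditions: HOCH2CH2OH (3 equiv), TsOH·H2O (2 mol %), toluene, reflux, Dean–Stark trap
Reagents that add atoms: ethane-1,2-diol, OCCO
Why: Acid-catalysed acetalisation driven by azeotropic removal of water; the aldehyde must be masked against n-BuLi, the aryl–rhodium species and the amide base of the next steps.

Step 3
Reactants: 3 2-[4-(benzyloxy)-3-bromo-5-methoxyphenyl]-1,3-dioxolane
Product: 6 [2-(benzyloxy)-5-(1,3-dioxolan-2-yl)-3-methoxyphenyl]boronic acid, via aryllithium 4 (not isolated), via lithium triisopropoxyborate 5 (not isolated)
Conditions: n-BuLi (1.05 equiv), THF, −78 °C; B(OiPr)3 (1.5 equiv), −78 °C to rt; aq. NH4Cl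
Reagents that add atoms: triisopropyl borate, CC(C)OB(OC(C)C)OC(C)C; water, O
Why: Bromine–lithium exchange is faster than any deprotonation at −78 °C and the dioxolane is inert to n-BuLi. The aryllithium 4 is trapped as the ate complex 5, which the weakly acidic work-up hydrolyses to the boronic acid without opening the acetal (lithiation–borylation).

Step 4
Reactants: 6 [2-(benzyloxy)-5-(1,3-dioxolan-2-yl)-3-methoxyphenyl]boronic acid; 7 ethyl (E)-4-[(tert-butyldimethylsilyl)oxy]but-2-enoate
Product: 8 ethyl (3S)-3-[2-(benzyloxy)-5-(1,3-dioxolan-2-yl)-3-methoxyphenyl]-4-[(tert-butyldimethylsilyl)oxy]butanoate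
Conditions: 7 (1.2 equiv), [Rh(nbd)2]BF4 (2 mol %), (R)-BINAP (2.4 mol %), Et3N (1 equiv), 1,4-dioxane/H2O (10:1), 35 °C
Reagents that add atoms: none
Why: Hayashi–Miyaura reaction: the aryl group passes from boron to the hydroxo complex of monovalent rhodium, the (E)-enoate inserts into the aryl–rhodium bond on the face left open by (R)-BINAP, and water releases the ester. This sets the 3S centre (the future C8), by analogy with (E)-crotonates. The mild temperature limits protodeboronation of the ortho-alkoxy boronic acid, and the acetal and silyl ether are inert to the near-neutral medium.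

Step 5
Reactants: 8 ethyl (3S)-3-[2-(benzyloxy)-5-(1,3-dioxolan-2-yl)-3-methoxyphenyl]-4-[(tert-butyldimethylsilyl)oxy]butanoate; 9 5-bromo-1,2,3-trimethoxybenzene
Product: 11 ethyl (3S)-3-[2-(benzyloxy)-5-(1,3-dioxolan-2-yl)-3-methoxyphenyl]-4-[(tert-butyldimethylsilyl)oxy]-2-(3,4,5-trimethoxyphenyl)butanoate (both C2 epimers), via lithium enolate 10 (not isolated)
Conditions: LiN(SiMe3)2 (2.3 equiv), toluene, −10 °C; then 9 (1.1 equiv), Pd(dba)2 (2 mol %), P(t-Bu)3 (2.2 mol %), rt to 50 °C; aq. NH4Cl
Reagents that add atoms: none
Why: Palladium-catalysed α-arylation of an ester enolate: 9 adds oxidatively to zerovalent palladium, enolate 10 transmetalates, and the bulky electron-rich phosphine drives reductive elimination of the C7–aryl bond. β-Branching slows Claisen self-condensation, there is no leaving group β to the enolate, and C8 is not acidic. The new C7 centre forms as a mixture, which does not matter because C7 becomes planar in step 8.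

Step 6
Reactants: 11 ethyl (3S)-3-[2-(benzyloxy)-5-(1,3-dioxolan-2-yl)-3-methoxyphenyl]-4-[(tert-butyldimethylsilyl)oxy]-2-(3,4,5-trimethoxyphenyl)butanoate (both C2 epimers)
Product: 12 (3S)-3-[2-(benzyloxy)-5-(1,3-dioxolan-2-yl)-3-methoxyphenyl]-4-[(tert-butyldimethylsilyl)oxy]-2-(3,4,5-trimethoxyphenyl)butanoic acid (both C2 epimers)
Conditions: LiOH·H2O (5 equiv), THF/MeOH/H2O (3:1:1), 50 °C; then AcOH to pH 5, 0 °C, extraction
Reagents that add atoms: lithium hydroxide, [Li+].[OH-]
Why: Saponification of the hindered ester by acyl–oxygen cleavage; the dioxolane and the primary silyl ether are stable to aqueous base. The acid is released only at pH 5 in the cold so that the aryl dioxolane is not hydrolysed.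

Step 7
Reactants: 12 (3S)-3-[2-(benzyloxy)-5-(1,3-dioxolan-2-yl)-3-methoxyphenyl]-4-[(tert-butyldimethylsilyl)oxy]-2-(3,4,5-trimethoxyphenyl)butanoic acid (both C2 epimers)
Product: 13 (3S)-4-[(tert-butyldimethylsilyl)oxy]-3-[5-(1,3-dioxolan-2-yl)-2-hydroxy-3-methoxyphenyl]-2-(3,4,5-trimethoxyphenyl)butanoic acid (both C2 epimers)
Conditions: H2 (1 atm), 10% Pd/C, EtOAc, rt; filtration, concentration below 25 °C, used at once
Reagents that add atoms: none
Why: Hydrogenolysis of the aryl benzyl ether over palladium under neutral conditions, which spares the acetal, the silyl ether and both stereocentres. The hydroxy acid is not stored, because acid or heat would close it to the six-membered aryl lactone.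

Step 8
Reactants: 13 (3S)-4-[(tert-butyldimethylsilyl)oxy]-3-[5-(1,3-dioxolan-2-yl)-2-hydroxy-3-methoxyphenyl]-2-(3,4,5-trimethoxyphenyl)butanoic acid (both C2 epimers)
Product: 15 tert-butyl{[(2R,3S)-5-(1,3-dioxolan-2-yl)-7-methoxy-2-(3,4,5-trimethoxyphenyl)-2,3-dihydro-1-benzofuran-3-yl]methoxy}dimethylsilane, via C7 benzylic cation 14 (not isolated)
Conditions: undivided cell, graphite anode, Pt cathode, 2,4,6-collidine (3 equiv), n-Bu4NPF6 (0.1 M), 3 Å molecular sieves, MeCN, constant current (ca. 5 mA cm−2, 2.2–2.5 F/mol), rt
Reagents that add atoms: none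
Why: Proposed new method: the collidine-paired carboxylate of 13 gives up one electron at graphite and loses CO2, and the C7 benzylic radical, far easier to oxidise than the carboxylate, is oxidised at once to cation 14, which the para methoxy group of ring A stabilises. The closest known reaction type is the Hofer–Moest (non-Kolbe) decarboxylative etherification of arylacetic and other cation-stabilising acids with added alcohols at carbon anodes in collidine-buffered media; a tethered phenol has not been shown as the trap. Ring C closes by 5-exo attack of the phenol oxygen O4' on the planar C7 cation, collidine takes the proton, and protons are reduced to hydrogen at the cathode. The new C7 centre is controlled by C8: in the closing conformer ring A turns away from the C9 silyloxymethyl arm, so the 2,3-trans ring (2R,3S) forms, which is also the more stable isomer, and both C7 epimers of 13 converge because the cation is planar. The step needs electron transfer from the carboxylate and not from the phenol or the alkoxyarenes; in the substrate only the carboxyl group is acidic enough to pair with collidine and adsorb as the anion, the phenol O–H is tied up in a hydrogen bond to the C5' methoxy oxygen, and low current density with limited charge keeps the potential at the foot of the wave. It also needs ring closure to outrun loss of H8 from 14 and capture by acetonitrile, which the 1,5-placement of O4' should secure. The dioxolane and the silyl ether are inert in the buffered medium.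

Step 9
Reactants: 15 tert-butyl{[(2R,3S)-5-(1,3-dioxolan-2-yl)-7-methoxy-2-(3,4,5-trimethoxyphenyl)-2,3-dihydro-1-benzofuran-3-yl]methoxy}dimethylsilane
Product: 17 methyl (E)-3-[(2R,3S)-3-(hydroxymethyl)-7-methoxy-2-(3,4,5-trimethoxyphenyl)-2,3-dihydro-1-benzofuran-5-yl]prop-2-enoate, via hydroxy aldehyde 16 (not isolated)
Conditions: 1 M aq. HCl, THF, rt; then NaHCO3 to pH 7–8, Ph3P=CHCO2Me (1.5 equiv), 40 °C
Reagents that add atoms: methyl (triphenyl-λ5-phosphanylidene)acetate, COC(=O)C=P(c1ccccc1)(c1ccccc1)c1ccccc1
Why: Acid-catalysed hydrolysis removes the aryl dioxolane and the primary silyl ether to give 16. After neutralisation the stabilised ylide condenses with the aryl aldehyde in the aqueous THF (Wittig reaction) and gives the E enoate. Neither stereocentre is touched, and should C7–O4' ionise in the acid it can only re-close to the trans ring.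

Step 10
Reactants: 17 methyl (E)-3-[(2R,3S)-3-(hydroxymethyl)-7-methoxy-2-(3,4,5-trimethoxyphenyl)-2,3-dihydro-1-benzofuran-5-yl]prop-2-enoate
Product: 18 (E)-3-[(2R,3S)-3-(hydroxymethyl)-7-methoxy-2-(3,4,5-trimethoxyphenyl)-2,3-dihydro-1-benzofuran-5-yl]prop-2-en-1-ol, the target (7R,8S,7'E)
Conditions: i-Bu2AlH (3.5 equiv), CH2Cl2, −78 to 0 °C; aq. potassium sodium tartrate
Reagents that add atoms: none
Why: i-Bu2AlH reduces the conjugated methyl ester to the allylic alcohol by 1,2-hydride delivery without touching the alkene; the free C9 hydroxyl only consumes one equivalent of hydride. The neutral tartrate work-up protects the acid-sensitive cinnamyl alcohol.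

## Compound list

1 | 3-bromo-4-hydroxy-5-methoxybenzaldehyde (5-bromovanillin) | COc1cc(C=O)cc(Br)c1O | starting material
2 | 4-(benzyloxy)-3-bromo-5-methoxybenzaldehyde | COc1cc(C=O)cc(Br)c1OCc1ccccc1 | intermediate
3 | 2-[4-(benzyloxy)-3-bromo-5-methoxyphenyl]-1,3-dioxolane | COc1cc(C2OCCO2)cc(Br)c1OCc1ccccc1 | intermediate
4 | [2-(benzyloxy)-5-(1,3-dioxolan-2-yl)-3-methoxyphenyl]lithium | COc1cc(C2OCCO2)cc([Li])c1OCc1ccccc1 | intermediate (not isolated)
5 | lithium [2-(benzyloxy)-5-(1,3-dioxolan-2-yl)-3-methoxyphenyl]tri(propan-2-yloxy)borate | [Li+].COc1cc(C2OCCO2)cc([B-](OC(C)C)(OC(C)C)OC(C)C)c1OCc1ccccc1 | intermediate (not isolated)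
6 | [2-(benzyloxy)-5-(1,3-dioxolan-2-yl)-3-methoxyphenyl]boronic acid | COc1cc(C2OCCO2)cc(B(O)O)c1OCc1ccccc1 | intermediate
7 | ethyl (E)-4-[(tert-butyldimethylsilyl)oxy]but-2-enoate | CCOC(=O)/C=C/CO[Si](C)(C)C(C)(C)C | starting material
8 | ethyl (3S)-3-[2-(benzyloxy)-5-(1,3-dioxolan-2-yl)-3-methoxyphenyl]-4-[(tert-butyldimethylsilyl)oxy]butanoate | CCOC(=O)C[C@H](CO[Si](C)(C)C(C)(C)C)c1cc(C2OCCO2)cc(OC)c1OCc1ccccc1 | intermediate
9 | 5-bromo-1,2,3-trimethoxybenzene | COc1cc(Br)cc(OC)c1OC | starting material
10 | lithium enolate of 8 (3S) | [Li]OC(OCC)=C[C@H](CO[Si](C)(C)C(C)(C)C)c1cc(C2OCCO2)cc(OC)c1OCc1ccccc1 | intermediate (not isolated)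
11 | ethyl (3S)-3-[2-(benzyloxy)-5-(1,3-dioxolan-2-yl)-3-methoxyphenyl]-4-[(tert-butyldimethylsilyl)oxy]-2-(3,4,5-trimethoxyphenyl)butanoate (both C2 epimers) | CCOC(=O)C(c1cc(OC)c(OC)c(OC)c1)[C@H](CO[Si](C)(C)C(C)(C)C)c1cc(C2OCCO2)cc(OC)c1OCc1ccccc1 | intermediate
12 | (3S)-3-[2-(benzyloxy)-5-(1,3-dioxolan-2-yl)-3-methoxyphenyl]-4-[(tert-butyldimethylsilyl)oxy]-2-(3,4,5-trimethoxyphenyl)butanoic acid (both C2 epimers) | OC(=O)C(c1cc(OC)c(OC)c(OC)c1)[C@H](CO[Si](C)(C)C(C)(C)C)c1cc(C2OCCO2)cc(OC)c1OCc1ccccc1 | intermediate
13 | (3S)-4-[(tert-butyldimethylsilyl)oxy]-3-[5-(1,3-dioxolan-2-yl)-2-hydroxy-3-methoxyphenyl]-2-(3,4,5-trimethoxyphenyl)butanoic acid (both C2 epimers; C8 defined, C7 either) | OC(=O)C(c1cc(OC)c(OC)c(OC)c1)[C@H](CO[Si](C)(C)C(C)(C)C)c1cc(C2OCCO2)cc(OC)c1O | intermediate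
14 | (2S)-3-[(tert-butyldimethylsilyl)oxy]-2-[5-(1,3-dioxolan-2-yl)-2-hydroxy-3-methoxyphenyl]-1-(3,4,5-trimethoxyphenyl)propan-1-ylium (C7 cation) | COc1cc([CH+][C@H](CO[Si](C)(C)C(C)(C)C)c2cc(C3OCCO3)cc(OC)c2O)cc(OC)c1OC | intermediate (not isolated)
15 | tert-butyl{[(2R,3S)-5-(1,3-dioxolan-2-yl)-7-methoxy-2-(3,4,5-trimethoxyphenyl)-2,3-dihydro-1-benzofuran-3-yl]methoxy}dimethylsilane (2,3-trans) | COc1cc([C@@H]2Oc3c(OC)cc(C4OCCO4)cc3[C@H]2CO[Si](C)(C)C(C)(C)C)cc(OC)c1OC | intermediate
16 | (2R,3S)-3-(hydroxymethyl)-7-methoxy-2-(3,4,5-trimethoxyphenyl)-2,3-dihydro-1-benzofuran-5-carbaldehyde | COc1cc([C@@H]2Oc3c(OC)cc(C=O)cc3[C@H]2CO)cc(OC)c1OC | intermediate (not isolated)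
17 | methyl (E)-3-[(2R,3S)-3-(hydroxymethyl)-7-methoxy-2-(3,4,5-trimethoxyphenyl)-2,3-dihydro-1-benzofuran-5-yl]prop-2-enoate | COc1cc([C@@H]2Oc3c(OC)cc(/C=C/C(=O)OC)cc3[C@H]2CO)cc(OC)c1OC | intermediate
18 | (E)-3-[(2R,3S)-3-(hydroxymethyl)-7-methoxy-2-(3,4,5-trimethoxyphenyl)-2,3-dihydro-1-benzofuran-5-yl]prop-2-en-1-ol, i.e. (−)-(7R,8S,7'E)-3,4,5,5'-tetramethoxy-4',7-epoxy-8,3'-neolign-7'-ene-9,9'-diol | COc1cc([C@@H]2Oc3c(OC)cc(/C=C/CO)cc3[C@H]2CO)cc(OC)c1OC | target

## Step count and risks

Total step count: 10 steps. Longest linear sequence: 10 steps (1 to 18; 7 and 9 enter as purchased compounds).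

Least certain steps, in order of risk:

Step 8 (key step, carries the label). The most likely failure is electron transfer from the phenol instead of the carboxylate. The base can assist this by taking the phenol proton, and the result would be dearomatisation of ring B or formation of an ortho-quinone methide at C8 with loss of the stereocentre. Further risks are over-oxidation of the electron-rich product once the acid is consumed and loss of H8 from the cation before ring closure. Activating the carboxyl group of 13 as a redox-active ester is not a way out, because activation next to the free phenol would close the six-membered aryl lactone.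

The fallback uses known chemistry and keeps the phenol masked while the cation is made. It sets out from 12:
- Classical Hofer–Moest electrolysis in methanol (graphite anode, NaOMe 0.2 equiv, undivided cell) should give the C7 methyl ether 2-{4-(benzyloxy)-3-[(2S)-3-[(tert-butyldimethylsilyl)oxy]-1-methoxy-1-(3,4,5-trimethoxyphenyl)propan-2-yl]-5-methoxyphenyl}-1,3-dioxolane F1 as a mixture of C7 epimers.
- Hydrogenolysis (H2, 10% Pd/C, EtOAc) should then free the phenol 2-[(2S)-3-[(tert-butyldimethylsilyl)oxy]-1-methoxy-1-(3,4,5-trimethoxyphenyl)propan-2-yl]-4-(1,3-dioxolan-2-yl)-6-methoxyphenol F2.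
- Aqueous CF3CO2H in CH2Cl2 should ionise the benzylic ether, let the phenol close ring C to the trans ring under thermodynamic control, and cleave the dioxolane and the silyl ether in the same operation.

The sequence comes back to the route at 16, which is then treated with the ylide as in the second stage of step 9.

Step 5. The enolate of 8 is β-branched, so coupling may be slow, and Claisen self-condensation of the ethyl ester or decay of the catalyst under the strongly basic conditions could take over. The fallback separates enolate formation from the metal-catalysed step. It sets out from 8: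
- Bromination of the lithium enolate (LiN(SiMe3)2, THF, −78 °C; NBS) should give ethyl (3S)-3-[2-(benzyloxy)-5-(1,3-dioxolan-2-yl)-3-methoxyphenyl]-2-bromo-4-[(tert-butyldimethylsilyl)oxy]butanoate F3.
- The α-bromo ester is then arylated with (3,4,5-trimethoxyphenyl)boronic acid under catalysis by zerovalent nickel (Ni(PPh3)4, K3PO4, toluene, 80 °C), a known coupling of α-halo carbonyl compounds that proceeds through an α-carbonyl radical.

It comes back at 11.

Step 4. The ortho-alkoxy arylboronic acid may lose boron by protonolysis before it transmetalates, and facial selectivity may be poorer than with simple crotonates because of the ortho substituent and the γ-silyloxy group. The fallback sets C8 by hydride delivery instead of aryl delivery. It sets out from 3 and 7: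
- A Mizoroki–Heck reaction (Pd(OAc)2, P(o-tol)3, Et3N, DMF, 100 °C) should give ethyl (Z)-3-[2-(benzyloxy)-5-(1,3-dioxolan-2-yl)-3-methoxyphenyl]-4-[(tert-butyldimethylsilyl)oxy]but-2-enoate F4 (aryl trans to the ester group).
- Asymmetric conjugate reduction with a copper hydride of monovalent copper (Cu(OAc)2, DTBM-SEGPHOS of the appropriate hand, (EtO)2MeSiH, t-BuOH, toluene) then sets the stereocentre.

It comes back at 8.

Step 7. Once the phenol is free, the hydroxy acid can close to the six-membered aryl lactone, and the free carboxylic acid may promote hydrogenolysis of the benzylic acetal C–O bond. The fallback removes the benzyl group before the acid exists. It sets out from 11: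
- Hydrogenolysis (H2, 10% Pd/C, EtOAc) should give ethyl (3S)-4-[(tert-butyldimethylsilyl)oxy]-3-[5-(1,3-dioxolan-2-yl)-2-hydroxy-3-methoxyphenyl]-2-(3,4,5-trimethoxyphenyl)butanoate F5.
- LiOH in aqueous THF then cleaves the ester with help from the neighbouring phenoxide, through the transient lactone (4S)-4-{[(tert-butyldimethylsilyl)oxy]methyl}-6-(1,3-dioxolan-2-yl)-8-methoxy-3-(3,4,5-trimethoxyphenyl)-3,4-dihydro-2H-chromen-2-one F6.
- Neutralisation only to pH 6–7 delivers the carboxylate salt, so the free acid is never exposed to acid.

It comes back at 13, which goes directly into step 8.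

## Further compounds

F1 | step 8 | 2-{4-(benzyloxy)-3-[(2S)-3-[(tert-butyldimethylsilyl)oxy]-1-methoxy-1-(3,4,5-trimethoxyphenyl)propan-2-yl]-5-methoxyphenyl}-1,3-dioxolane (both C7 epimers) | COC(c1cc(OC)c(OC)c(OC)c1)[C@H](CO[Si](C)(C)C(C)(C)C)c1cc(C2OCCO2)cc(OC)c1OCc1ccccc1
F2 | step 8 | 2-[(2S)-3-[(tert-butyldimethylsilyl)oxy]-1-methoxy-1-(3,4,5-trimethoxyphenyl)propan-2-yl]-4-(1,3-dioxolan-2-yl)-6-methoxyphenol (both C7 epimers) | COC(c1cc(OC)c(OC)c(OC)c1)[C@H](CO[Si](C)(C)C(C)(C)C)c1cc(C2OCCO2)cc(OC)c1O
F3 | step 5 | ethyl (3S)-3-[2-(benzyloxy)-5-(1,3-dioxolan-2-yl)-3-methoxyphenyl]-2-bromo-4-[(tert-butyldimethylsilyl)oxy]butanoate (both C2 epimers) | CCOC(=O)C(Br)[C@H](CO[Si](C)(C)C(C)(C)C)c1cc(C2OCCO2)cc(OC)c1OCc1ccccc1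
F4 | step 4 | ethyl (Z)-3-[2-(benzyloxy)-5-(1,3-dioxolan-2-yl)-3-methoxyphenyl]-4-[(tert-butyldimethylsilyl)oxy]but-2-enoate | CCOC(=O)/C=C(\CO[Si](C)(C)C(C)(C)C)c1cc(C2OCCO2)cc(OC)c1OCc1ccccc1
F5 | step 7 | ethyl (3S)-4-[(tert-butyldimethylsilyl)oxy]-3-[5-(1,3-dioxolan-2-yl)-2-hydroxy-3-methoxyphenyl]-2-(3,4,5-trimethoxyphenyl)butanoate (both C2 epimers) | CCOC(=O)C(c1cc(OC)c(OC)c(OC)c1)[C@H](CO[Si](C)(C)C(C)(C)C)c1cc(C2OCCO2)cc(OC)c1O
F6 | step 7 | (4S)-4-{[(tert-butyldimethylsilyl)oxy]methyl}-6-(1,3-dioxolan-2-yl)-8-methoxy-3-(3,4,5-trimethoxyphenyl)-3,4-dihydro-2H-chromen-2-one (both C3 epimers) | COc1cc(C2OCCO2)cc2c1OC(=O)C(c1cc(OC)c(OC)c(OC)c1)[C@@H]2CO[Si](C)(C)C(C)(C)C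
A1 | alternative 1 | methyl (E)-3-{3-[(1R,2S)-3-[(tert-butyldimethylsilyl)oxy]-1-(4,4,5,5-tetramethyl-1,3,2-dioxaborolan-2-yl)-1-(3,4,5-trimethoxyphenyl)propan-2-yl]-5-methoxy-4-(methoxymethoxy)phenyl}prop-2-enoate | COc1cc(cc(OC)c1OC)[C@H](B1OC(C)(C)C(C)(C)O1)[C@H](CO[Si](C)(C)C(C)(C)C)c1cc(/C=C/C(=O)OC)cc(OC)c1OCOC
A2 | alternative 1 | (E)-tert-butyldimethyl{[3-(4,4,5,5-tetramethyl-1,3,2-dioxaborolan-2-yl)prop-2-en-1-yl]oxy}silane | CC(C)(C)[Si](C)(C)OC/C=C/B1OC(C)(C)C(C)(C)O1
A3 | alternative 1 | (3,4,5-trimethoxyphenyl)lithium | [Li]c1cc(OC)c(OC)c(OC)c1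
A4 | alternative 1 | methyl (E)-3-[3-bromo-5-methoxy-4-(methoxymethoxy)phenyl]prop-2-enoate | COC(=O)/C=C/c1cc(Br)c(OCOC)c(OC)c1
A5 | alternative 2 | methyl (2R,3S)-cis-5-bromo-7-methoxy-2-(3,4,5-trimethoxyphenyl)-2,3-dihydro-1-benzofuran-3-carboxylate | COc1cc([C@@H]2Oc3c(OC)cc(Br)cc3[C@@H]2C(=O)OC)cc(OC)c1OC
A6 | alternative 2 | methyl 2-{5-bromo-3-methoxy-2-[(3,4,5-trimethoxyphenyl)methoxy]phenyl}-2-diazoacetate | COC(=O)C(=[N+]=[N-])c1cc(Br)cc(OC)c1OCc1cc(OC)c(OC)c(OC)c1
A7 | alternative 2 | methyl (2R,3R)-trans-5-bromo-7-methoxy-2-(3,4,5-trimethoxyphenyl)-2,3-dihydro-1-benzofuran-3-carboxylate | COc1cc([C@@H]2Oc3c(OC)cc(Br)cc3[C@H]2C(=O)OC)cc(OC)c1OC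
A8 | alternative 3 | {[(2R,3S)-5-bromo-7-methoxy-2-(3,4,5-trimethoxyphenyl)-2,3-dihydro-1-benzofuran-3-yl]methoxy}(tert-butyl)dimethylsilane (2,3-trans) | COc1cc([C@@H]2Oc3c(OC)cc(Br)cc3[C@H]2CO[Si](C)(C)C(C)(C)C)cc(OC)c1OC
A9 | alternative 3 | 4-bromo-2-{2-[(tert-butyldimethylsilyl)oxy]-1-(4-methylbenzenesulfonyl)ethyl}-6-methoxyphenol (racemic) | COc1cc(Br)cc(C(CO[Si](C)(C)C(C)(C)C)S(=O)(=O)c2ccc(C)cc2)c1O
A10 | alternative 3 | (2R,5R)-2,5-dimethyl-1-[(3,4,5-trimethoxyphenyl)methyl]thiolan-1-ium tetrafluoroborate (antipode to be chosen by the sense of induction) | C[C@@H]1CC[C@@H](C)[S+]1Cc1cc(OC)c(OC)c(OC)c1.F[B-](F)(F)F
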